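**Plan**

- Numbering: C1 = prenyl bridgehead, C2–C3(aroyl)–C4 = enolised diketone, C5 = geranyl bridgehead, C6H2, C7H(prenyl), C8Me2, C9 = bridging ketone. Ring A = C1-C2-C3-C4-C5-C9 and ring B = C1-C8-C7-C6-C5-C9.
- Cuts, in retrosynthetic order: C3–aroyl, the C7 side-chain alkene, C7–H, C7–C8 (opens ring B), alkyne–ester carbon, C5–geranyl, C5–C6, C1–prenyl. C1–C8 is never made, because it is the ring–acetyl bond of a commercial acetophenone.
- Enabling feature: C8 is a quaternary carbon with two methyl groups on bridgehead C1, and C7 lies two atoms from bridgehead C5. An isopropenyl group on C1 and a butynoate arm on C5, cis and 1,3-diaxial on ring A, therefore need only one hydrogen atom to close ring B at C7–C8.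
- Forward: ring A is the benzene ring, dearomatised at C1 (allylation, metathesis) and quaternised at C5 (propargyl, then geranyl). Ring B follows by radical closure, then C7 reduction, side-chain Wittig reaction, C3 aroylation and deprotection.
- Stereochemistry: C1 comes from resolution of an early vinylogous acid. C5 comes from 1,3-induction by C1 (geranyl enters anti to isopropenyl). C7 comes from copper hydride attack on the exo face, which turns the side chain endo.

Key step: step 9

Remark: step 5 uses the enantiomer of the amine that gives the less soluble salt with the wanted (S)-acid.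

Remark: while the isopropenyl group shares C1 with an allyl or prenyl group the two form a 1,5-diene, so every operation up to the key step stays at or below 55 °C to keep the Cope rearrangement silent.

Remark: the methyl enol ether sits on O2, where the dearomatisation leaves it; this confines the enolate chemistry to C5 and leads to the same enolised diketone at the end.

**Step 1**
Reactants: 1 4'-hydroxy-2',6'-dimethoxyacetophenone; 2 methyltriphenylphosphonium bromide
Product: 3 3,5-dimethoxy-4-(prop-1-en-2-yl)phenol
Conditions: 2 (3 equiv), KOtBu (3 equiv), THF, 0 °C; then 1, 0 → 50 °C; aq NH4Cl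
Reagents that add atoms: methyltriphenylphosphonium bromide 2, C[P+](c1ccccc1)(c1ccccc1)c1ccccc1.[Br-]
Why: Wittig methylenation with excess non-stabilised ylide, as is usual for free hydroxyacetophenones: the first equivalent only makes the phenoxide, and because the two ortho methoxy groups twist the acetyl group out of the ring plane this phenoxide cannot deactivate the carbonyl group by conjugation.

**Step 2**
Reactants: 3 3,5-dimethoxy-4-(prop-1-en-2-yl)phenol; 4 allyl methyl carbonate
Product: 5 4-allyl-3,5-dimethoxy-4-(prop-1-en-2-yl)cyclohexa-2,5-dien-1-one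
Conditions: 4 (1.5 equiv), Pd(OAc)2 (5 mol %), PPh3 (20 mol %), Ti(OiPr)4 (25 mol %), toluene, 50 °C
Reagents that add atoms: allyl methyl carbonate 4, C=CCOC(=O)OC
Why: Dearomative Tsuji–Trost allylation, the known para C-allylation of 4-substituted 3,5-dimethoxyphenols: O-allylation is reversible under zerovalent palladium, the titanium phenoxide shields the ortho carbons, and the para carbon C1, activated by the phenoxide and both methoxy groups, attacks the allylpalladium cation irreversibly to give an achiral dienone.

**Step 3**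
Reactants: 5 4-allyl-3,5-dimethoxy-4-(prop-1-en-2-yl)cyclohexa-2,5-dien-1-one; 6 2-methyl-2-butene
Product: 7 3,5-dimethoxy-4-(3-methylbut-2-enyl)-4-(prop-1-en-2-yl)cyclohexa-2,5-dien-1-one
Conditions: 6 (excess), second-generation Grubbs catalyst (3 mol %), CH2Cl2, 35 °C
Reagents that add atoms: 2-methyl-2-butene 6, CC=C(C)C
Why: Olefin cross-metathesis: only the monosubstituted allyl alkene engages the ruthenium carbene, the isopropenyl group on a quaternary carbon and the trisubstituted ring enol ethers are spectators, and loss of volatile propene drives the exchange to the prenyl group.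

**Step 4**
Reactants: 7 3,5-dimethoxy-4-(3-methylbut-2-enyl)-4-(prop-1-en-2-yl)cyclohexa-2,5-dien-1-one
Product: 8 rac-3-hydroxy-5-methoxy-4-(3-methylbut-2-enyl)-4-(prop-1-en-2-yl)cyclohexa-2,5-dien-1-one
Conditions: NaOH (2 equiv), MeOH–H2O 3:1, 55 °C; then cold 1 M HCl to pH 4
Reagents that add atoms: sodium hydroxide, [Na+].[OH-]
Why: Hydrolysis of a vinylogous ester by addition–elimination: the vinylogous carboxylate formed after the first cleavage repels hydroxide, so the reaction stops at the mono-acid, in which C1 has become a stereocentre (racemic at this point).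

**Step 5**
Reactants: 8 rac-3-hydroxy-5-methoxy-4-(3-methylbut-2-enyl)-4-(prop-1-en-2-yl)cyclohexa-2,5-dien-1-one; 9 1-phenylethylamine of the appropriate hand
Product: 10 1-phenylethylammonium salt of the (S)-enantiomer of 8
Conditions: 9 (0.5 equiv), EtOAc–heptane, 50 → 5 °C; two recrystallisations
Reagents that add atoms: 1-phenylethylamine 9, CC(N)c1ccccc1
Why: Classical resolution through diastereomeric ammonium salts by the half-equivalent method, feasible because 8 is about as acidic as a carboxylic acid and configurationally stable (the methyl ether cannot migrate); this step fixes the absolute configuration at C1.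

**Step 6**
Reactants: 10 1-phenylethylammonium salt of the (S)-enantiomer of 8; 11 propargyl bromide
Product: 13 (4S)-3-hydroxy-5-methoxy-4-(3-methylbut-2-enyl)-4-(prop-1-en-2-yl)-2-(prop-2-ynyl)cyclohexa-2,5-dien-1-one, via potassium enolate 12 (not isolated)
Conditions: KOH (1.0 equiv), H2O, MTBE wash (removes the amine); aqueous layer, MeOH, 11 (1.2 equiv), 0 °C → rt
Reagents that add atoms: propargyl bromide 11, C#CCBr
Why: C-alkylation of a cyclic 1,3-diketone enolate with a propargylic bromide in protic medium, where hydrogen bonding to oxygen favours attack through carbon; the charge is confined to O9–C5–O4, so C3 stays silent, and the ester is added only in step 8 because an enol next to an ynoate would close to a furan by oxa-Michael addition.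

**Step 7**
Reactants: 13 (4S)-3-hydroxy-5-methoxy-4-(3-methylbut-2-enyl)-4-(prop-1-en-2-yl)-2-(prop-2-ynyl)cyclohexa-2,5-dien-1-one; 14 geranyl bromide
Product: 15 (2S,6R)-2-geranyl-5-methoxy-6-prenyl-6-isopropenyl-2-propargylcyclohex-4-ene-1,3-dione (ring C2 = C5 and ring C6 = C1 of the target; propargyl cis to isopropenyl)
Conditions: 14 (1.3 equiv), KOH (1.1 equiv), H2O–THF 1:1, 0 °C → rt
Reagents that add atoms: geranyl bromide 14, CC(C)=CCC/C(C)=C/CBr
Why: Second C-alkylation of the now 2-substituted 1,3-diketone with a soft allylic bromide creates quaternary C5; the nearly flat enolate is approached on the face that carries the slim C1–CH2 of the prenyl group and not on the face screened by the α-branched isopropenyl group (1,3-induction), which puts geranyl trans and propargyl cis to isopropenyl.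

**Step 8**
Reactants: 15 (2S,6R)-2-geranyl-5-methoxy-6-prenyl-6-isopropenyl-2-propargylcyclohex-4-ene-1,3-dione; 16 methyl chloroformate
Product: 18 (2S,6R)-2-geranyl-5-methoxy-2-(4-methoxy-4-oxobut-2-ynyl)-6-prenyl-6-isopropenylcyclohex-4-ene-1,3-dione, via lithium acetylide 17 (not isolated)
Conditions: LiN(SiMe3)2 (1.1 equiv), THF, −78 °C; then 16 (1.5 equiv), −78 → −40 °C
Reagents that add atoms: methyl chloroformate 16, COC(=O)Cl
Why: Carboxylation of a lithium acetylide with a chloroformate: the silylamide is basic enough only for the alkyne C–H (C3–H needs a dialkylamide and no enolisable hydrogen is left), and both ketones are shielded by quaternary neighbours at −78 °C.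

**Step 9**
Reactants: 18 (2S,6R)-2-geranyl-5-methoxy-2-(4-methoxy-4-oxobut-2-ynyl)-6-prenyl-6-isopropenylcyclohex-4-ene-1,3-dione
Product: 19 methyl (2Z)-2-[(1R,5S)-5-geranyl-2-methoxy-8,8-dimethyl-4,9-dioxo-1-prenylbicyclo[3.3.1]non-2-en-7-ylidene]acetate
Conditions: Fe(acac)3 (30 mol %), PhSiH3 (2 equiv, added over 2 h), EtOH–THF 4:1 (0.01 M), 25 °C, Ar
Reagents that add atoms: none
Why: Proposed new method: the iron hydride formed from Fe(acac)3 and PhSiH3 hands a hydrogen atom to the exposed =CH2 terminus of the isopropenyl group, which creates the second C8 methyl group and a nucleophilic tertiary C8 radical; this radical adds to C7, the β-carbon of the ynoate standing 1,3-diaxial to it on ring A, and the linear α-ester vinyl radical is reduced by divalent iron and protonated by EtOH (or takes hydrogen from a second hydride). The closest known reaction type is the hydrogen-atom-transfer initiated reductive Giese cyclisation of 1,1-disubstituted alkenes onto enones and acrylates that builds quaternary carbons; an alkynoate acceptor used to close a bridged ring between two quaternary centres goes beyond it. Ring B (C8, C1, C9, C5, C6, C7) closes in the 6-exo-dig mode. No stereocentre is created, because C7 stays sp2 and C1 and C5 are only tied together; hydrogen should reach the vinyl radical from the C6 side, away from the new quaternary C8, so the Z-enoate is expected, and any E isomer is carried along since step 10 erases the geometry. The step needs hydrogen transfer to the only 1,1-disubstituted alkene beside three trisubstituted ones, which the accessible terminal CH2, the low temperature and the slow silane addition secure, and it needs ring closure to outrun premature reduction of the C8 radical and the 1,2-shift of the C9 acyl or C2 vinyl group, which the cis-1,3-diaxial pre-organisation, the polarity match of radical and ynoate and the high dilution secure.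

**Step 10**
Reactants: 19 methyl (2Z)-2-[(1R,5S)-5-geranyl-2-methoxy-8,8-dimethyl-4,9-dioxo-1-prenylbicyclo[3.3.1]non-2-en-7-ylidene]acetate
Product: 20 methyl 2-[(1R,5S,7R)-5-geranyl-2-methoxy-8,8-dimethyl-4,9-dioxo-1-prenylbicyclo[3.3.1]non-2-en-7-yl]acetate (side chain endo)
Conditions: Cu(OAc)2·H2O (5 mol %), 1,2-bis(diphenylphosphino)benzene (5 mol %), MeSiH(OEt)2 (3 equiv), tBuOH (2 equiv), toluene, rt
Reagents that add atoms: none
Why: Copper hydride conjugate reduction of a β,β-disubstituted enoate: the phosphine-bound hydride can reach C7 only from the open exo face, since the endo face looks into the cleft above ring A, so H ends up exo and the acetate arm endo (7R) from either alkene isomer, while the push–pull C2=C3 alkene and the hindered ketones are not touched.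

**Step 11**
Reactants: 20 methyl 2-[(1R,5S,7R)-5-geranyl-2-methoxy-8,8-dimethyl-4,9-dioxo-1-prenylbicyclo[3.3.1]non-2-en-7-yl]acetate
Product: 21 2-[(1R,5S,7R)-5-geranyl-2-methoxy-8,8-dimethyl-4,9-dioxo-1-prenylbicyclo[3.3.1]non-2-en-7-yl]acetaldehyde
Conditions: iBu2AlH (1.05 equiv), CH2Cl2, −78 °C; MeOH, aq potassium sodium tartrate
Reagents that add atoms: none
Why: Partial ester reduction with iBu2AlH through the tetrahedral aluminium acetal that survives at −78 °C: the unhindered side-chain ester reacts before the C9 ketone (two quaternary neighbours) and the donor-deactivated C4 carbonyl group.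

**Step 12**
Reactants: 21 2-[(1R,5S,7R)-5-geranyl-2-methoxy-8,8-dimethyl-4,9-dioxo-1-prenylbicyclo[3.3.1]non-2-en-7-yl]acetaldehyde; 22 isopropyltriphenylphosphonium iodide
Product: 23 (1R,5S,7S)-5-geranyl-2-methoxy-8,8-dimethyl-1,7-diprenylbicyclo[3.3.1]non-2-ene-4,9-dione (C7 prenyl endo)
Conditions: 22 (2 equiv), KN(SiMe3)2 (1.9 equiv), THF, 0 °C; then 21, −78 → 0 °C
Reagents that add atoms: isopropyltriphenylphosphonium iodide 22, CC(C)[P+](c1ccccc1)(c1ccccc1)c1ccccc1.[I-]
Why: Wittig olefination with the non-stabilised isopropylidene ylide turns the aldehyde into the prenyl group; C7 is β to the aldehyde carbon and cannot epimerise, and the ketones are too hindered to compete.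

**Step 13**
Reactants: 24 3,4-dihydroxybenzoic acid
Product: 25 tert-butyldimethylsilyl 3,4-bis(tert-butyldimethylsilyloxy)benzoate
Conditions: tBuMe2SiCl (3.5 equiv), imidazole (7 equiv), DMF, rt
Reagents that add atoms: tert-butyldimethylsilyl chloride, CC(C)(C)[Si](C)(C)Cl
Why: Standard imidazole-promoted silylation of both phenols and the carboxylic acid.

**Step 14**
Reactants: 25 tert-butyldimethylsilyl 3,4-bis(tert-butyldimethylsilyloxy)benzoate
Product: 26 3,4-bis(tert-butyldimethylsilyloxy)benzoyl chloride
Conditions: (COCl)2 (1.2 equiv), DMF (cat.), CH2Cl2, 0 °C → rt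
Reagents that add atoms: oxalyl chloride, O=C(Cl)C(=O)Cl
Why: Direct conversion of a silyl ester into the acid chloride by Vilsmeier-type activation under neutral conditions that leave the aryl silyl ethers intact.

**Step 15**
Reactants: 23 (1R,5S,7S)-5-geranyl-2-methoxy-8,8-dimethyl-1,7-diprenylbicyclo[3.3.1]non-2-ene-4,9-dione; 26 3,4-bis(tert-butyldimethylsilyloxy)benzoyl chloride
Product: 28 (1R,5R,7S)-3-[3,4-bis(tert-butyldimethylsilyloxy)benzoyl]-5-geranyl-2-methoxy-8,8-dimethyl-1,7-diprenylbicyclo[3.3.1]non-2-ene-4,9-dione, via C3-lithio enol ether 27 (not isolated)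
Conditions: LiN(iPr)2 (1.5 equiv), THF, −78 °C; then 26 (2 equiv), −78 → −30 °C
Reagents that add atoms: 3,4-bis(tert-butyldimethylsilyloxy)benzoyl chloride 26, O=C(Cl)c1ccc(O[Si](C)(C)C(C)(C)C)c(O[Si](C)(C)C(C)(C)C)c1
Why: Vinylic lithiation of the β-methoxy enone at C3 followed by acylation, the established way to acylate such bicyclic enol ethers: C3–H is the only acidic C–H because both bridgeheads are quaternary, and the vinyllithium attacks the acid chloride faster than the silyl ethers.

**Step 16**
Reactants: 28 (1R,5R,7S)-3-[3,4-bis(tert-butyldimethylsilyloxy)benzoyl]-5-geranyl-2-methoxy-8,8-dimethyl-1,7-diprenylbicyclo[3.3.1]non-2-ene-4,9-dione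
Product: 29 (1S,5S,7S)-3-[3,4-bis(tert-butyldimethylsilyloxy)benzoyl]-5-geranyl-4-hydroxy-8,8-dimethyl-1,7-diprenylbicyclo[3.3.1]non-3-ene-2,9-dione
Conditions: LiCl (10 equiv), DMSO, 120 °C; then 0.5 M HCl
Reagents that add atoms: none
Why: SN2 dealkylation of the vinylogous methyl ester by chloride, driven by the stabilised triketone enolate; a Cope shift of the remaining allyl groups would need a bridgehead alkene, so the temperature is tolerated, and any aryl silyl ether lost here merely anticipates step 17.

**Step 17**
Reactants: 29 (1S,5S,7S)-3-[3,4-bis(tert-butyldimethylsilyloxy)benzoyl]-5-geranyl-4-hydroxy-8,8-dimethyl-1,7-diprenylbicyclo[3.3.1]non-3-ene-2,9-dione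
Product: 30 CNP0160101.2, (1S,5S,7S)-3-(3,4-dihydroxybenzoyl)-5-geranyl-4-hydroxy-8,8-dimethyl-1,7-diprenylbicyclo[3.3.1]non-3-ene-2,9-dione
Conditions: Bu4NF (2.5 equiv), AcOH (2.5 equiv), THF, 0 °C, Ar
Reagents that add atoms: none
Why: Fluoride desilylation of aryl silyl ethers, buffered with acetic acid so that the catechol and the enolised triketone are not exposed to base and air.

**Compound list**

1 | 4'-hydroxy-2',6'-dimethoxyacetophenone | CC(=O)c1c(OC)cc(O)cc1OC | starting material
2 | methyltriphenylphosphonium bromide | C[P+](c1ccccc1)(c1ccccc1)c1ccccc1.[Br-] | starting material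
3 | 3,5-dimethoxy-4-(prop-1-en-2-yl)phenol | CC(=C)c1c(OC)cc(O)cc1OC | intermediate
4 | allyl methyl carbonate | C=CCOC(=O)OC | starting material
5 | 4-allyl-3,5-dimethoxy-4-(prop-1-en-2-yl)cyclohexa-2,5-dien-1-one (achiral) | O=C1C=C(OC)C(CC=C)(C(C)=C)C(OC)=C1 | intermediate
6 | 2-methyl-2-butene | CC=C(C)C | starting material
7 | 3,5-dimethoxy-4-(3-methylbut-2-enyl)-4-(prop-1-en-2-yl)cyclohexa-2,5-dien-1-one (achiral) | O=C1C=C(OC)C(CC=C(C)C)(C(C)=C)C(OC)=C1 | intermediate
8 | rac-3-hydroxy-5-methoxy-4-(3-methylbut-2-enyl)-4-(prop-1-en-2-yl)cyclohexa-2,5-dien-1-one (racemate) | O=C1C=C(OC)C(CC=C(C)C)(C(C)=C)C(O)=C1 | intermediate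
9 | 1-phenylethylamine (one enantiomer; configuration of the amine not encoded in the SMILES of 9 and 10) | CC(N)c1ccccc1 | starting material
10 | 1-phenylethylammonium salt of the (S)-enantiomer of 8 | O=C1C=C(OC)[C@@](CC=C(C)C)(C(C)=C)C([O-])=C1.CC([NH3+])c1ccccc1 | intermediate
11 | propargyl bromide | C#CCBr | starting material
12 | potassium enolate of the (S)-enantiomer of 8 | O=C1C=C(OC)[C@@](CC=C(C)C)(C(C)=C)C([O-])=C1.[K+] | intermediate
13 | (4S)-3-hydroxy-5-methoxy-4-(3-methylbut-2-enyl)-4-(prop-1-en-2-yl)-2-(prop-2-ynyl)cyclohexa-2,5-dien-1-one | O=C1C=C(OC)[C@@](CC=C(C)C)(C(C)=C)C(O)=C1CC#C | intermediate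
14 | geranyl bromide | CC(C)=CCC/C(C)=C/CBr | starting material
15 | (2S,6R)-2-geranyl-5-methoxy-6-prenyl-6-isopropenyl-2-propargylcyclohex-4-ene-1,3-dione, propargyl cis to isopropenyl | CC(C)=CCC/C(C)=C/C[C@@]1(CC#C)C(=O)[C@](CC=C(C)C)(C(C)=C)C(OC)=CC1=O | intermediate
16 | methyl chloroformate | COC(=O)Cl | starting material
17 | lithium acetylide of 15 | CC(C)=CCC/C(C)=C/C[C@@]1(CC#C[Li])C(=O)[C@](CC=C(C)C)(C(C)=C)C(OC)=CC1=O | intermediate
18 | (2S,6R)-2-geranyl-5-methoxy-2-(4-methoxy-4-oxobut-2-ynyl)-6-prenyl-6-isopropenylcyclohex-4-ene-1,3-dione, butynoate cis to isopropenyl (key-step precursor) | CC(C)=CCC/C(C)=C/C[C@@]1(CC#CC(=O)OC)C(=O)[C@](CC=C(C)C)(C(C)=C)C(OC)=CC1=O | intermediate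
19 | methyl (2Z)-2-[(1R,5S)-5-geranyl-2-methoxy-8,8-dimethyl-4,9-dioxo-1-prenylbicyclo[3.3.1]non-2-en-7-ylidene]acetate (key-step product) | CC(C)=CCC/C(C)=C/C[C@]12C/C(=C/C(=O)OC)C(C)(C)[C@](CC=C(C)C)(C(OC)=CC1=O)C2=O | intermediate
20 | methyl 2-[(1R,5S,7R)-5-geranyl-2-methoxy-8,8-dimethyl-4,9-dioxo-1-prenylbicyclo[3.3.1]non-2-en-7-yl]acetate, side chain endo | CC(C)=CCC/C(C)=C/C[C@]12C[C@H](CC(=O)OC)C(C)(C)[C@](CC=C(C)C)(C(OC)=CC1=O)C2=O | intermediate
21 | 2-[(1R,5S,7R)-5-geranyl-2-methoxy-8,8-dimethyl-4,9-dioxo-1-prenylbicyclo[3.3.1]non-2-en-7-yl]acetaldehyde | CC(C)=CCC/C(C)=C/C[C@]12C[C@H](CC=O)C(C)(C)[C@](CC=C(C)C)(C(OC)=CC1=O)C2=O | intermediate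
22 | isopropyltriphenylphosphonium iodide | CC(C)[P+](c1ccccc1)(c1ccccc1)c1ccccc1.[I-] | starting material
23 | (1R,5S,7S)-5-geranyl-2-methoxy-8,8-dimethyl-1,7-diprenylbicyclo[3.3.1]non-2-ene-4,9-dione, C7 prenyl endo | CC(C)=CCC/C(C)=C/C[C@]12C[C@H](CC=C(C)C)C(C)(C)[C@](CC=C(C)C)(C(OC)=CC1=O)C2=O | intermediate
24 | 3,4-dihydroxybenzoic acid | O=C(O)c1ccc(O)c(O)c1 | starting material
25 | tert-butyldimethylsilyl 3,4-bis(tert-butyldimethylsilyloxy)benzoate | CC(C)(C)[Si](C)(C)OC(=O)c1ccc(O[Si](C)(C)C(C)(C)C)c(O[Si](C)(C)C(C)(C)C)c1 | intermediate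
26 | 3,4-bis(tert-butyldimethylsilyloxy)benzoyl chloride | O=C(Cl)c1ccc(O[Si](C)(C)C(C)(C)C)c(O[Si](C)(C)C(C)(C)C)c1 | intermediate
27 | C3-lithio derivative of 23 | CC(C)=CCC/C(C)=C/C[C@]12C[C@H](CC=C(C)C)C(C)(C)[C@](CC=C(C)C)(C(OC)=C([Li])C1=O)C2=O | intermediate
28 | (1R,5R,7S)-3-[3,4-bis(tert-butyldimethylsilyloxy)benzoyl]-5-geranyl-2-methoxy-8,8-dimethyl-1,7-diprenylbicyclo[3.3.1]non-2-ene-4,9-dione | CC(C)=CCC/C(C)=C/C[C@]12C[C@H](CC=C(C)C)C(C)(C)[C@](CC=C(C)C)(C(OC)=C(C(=O)c3ccc(O[Si](C)(C)C(C)(C)C)c(O[Si](C)(C)C(C)(C)C)c3)C1=O)C2=O | intermediate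
29 | (1S,5S,7S)-3-[3,4-bis(tert-butyldimethylsilyloxy)benzoyl]-5-geranyl-4-hydroxy-8,8-dimethyl-1,7-diprenylbicyclo[3.3.1]non-3-ene-2,9-dione | CC(C)=CCC/C(C)=C/C[C@]12C[C@H](CC=C(C)C)C(C)(C)[C@](CC=C(C)C)(C(=O)C(C(=O)c3ccc(O[Si](C)(C)C(C)(C)C)c(O[Si](C)(C)C(C)(C)C)c3)=C1O)C2=O | intermediate
30 | CNP0160101.2, (1S,5S,7S)-3-(3,4-dihydroxybenzoyl)-5-geranyl-4-hydroxy-8,8-dimethyl-1,7-diprenylbicyclo[3.3.1]non-3-ene-2,9-dione | CC(C)=CCC/C(C)=C/C[C@]12C[C@H](CC=C(C)C)C(C)(C)[C@](CC=C(C)C)(C(=O)C(C(=O)c3ccc(O)c(O)c3)=C1O)C2=O | target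

Total step count: 17.
Longest linear sequence: 15 steps (steps 1–12 and 15–17, from 1).

**Steps most likely to fail**

1. Step 9 (new method).
   - Risk: hydrogen transfer may stray to the prenyl and geranyl alkenes. The C8 radical may be reduced before it cyclises. The C9 acyl or C2 vinyl group may migrate to it with ring expansion.
   - Fallback, from 15 back to 19: the radical is made by halogen abstraction instead of hydrogen transfer, so that hydrogen delivery and C–C bond formation are separated. Cobalt-mediated Markovnikov hydrochlorination of the isopropenyl group of 15 (Co(acac)2, tBuOOH, Et3SiH, TsCl, nPrOH, rt) is a known hydrofunctionalisation whose product can be purified before any ring closure. It gives the tertiary chloride F1. Carboxylation as in step 8 gives the chloro ynoate F2. (Me3Si)3SiH with Et3B and air in dilute toluene at rt abstracts chlorine, and the classical silane-mediated 6-exo-dig radical cyclisation onto the ynoate, with a slow hydrogen donor as the only reductant, returns 19.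

2. Step 7.
   - Risk: O-alkylation of the hindered enolate and weak discrimination between the two faces of C5.
   - Fallback, from 13 back to 15: a Tsuji–Trost allylation replaces the SN2 alkylation. Geraniol and methyl chloroformate 16 (pyridine, CH2Cl2, 0 °C) give geranyl methyl carbonate F3, which ionises with Pd(PPh3)4 in THF at rt to the geranylpalladium cation. O-allylation is reversible under zerovalent palladium, so material funnels to the C-allylated diketone. Attack takes place at the unsubstituted allyl terminus. The much bulkier electrophile should sharpen the preference for the face anti to the isopropenyl group.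

3. Step 10.
   - Risk: slow hydride delivery to the neopentyl C7, leakage through the endo face, or competing 1,2-reduction.
   - Fallback, from 19 back to 21 (20 is bypassed): the oxidation level is changed and the hydride is delivered under catalyst control. iBu2AlH (2.2 equiv, CH2Cl2, −78 °C) gives the allylic alcohol F4 and MnO2 (CH2Cl2, rt) gives the enal F5. Organocatalytic transfer hydrogenation through the iminium ion follows (Hantzsch ester, the matched antipode of a chiral 2-tert-butylimidazolidinone trifluoroacetate, CHCl3, −30 °C). This reaction is known for β,β-disubstituted enals and is convergent for alkene isomers. It touches only the enal and gives aldehyde 21 directly.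

**Further compounds**

F1 | step 9 | tertiary chloride, 15 with C(CH3)2Cl in place of isopropenyl, configured as 15 | CC(C)=CCC/C(C)=C/C[C@@]1(CC#C)C(=O)[C@](CC=C(C)C)(C(C)(C)Cl)C(OC)=CC1=O
F2 | step 9 | chloro ynoate, 18 with C(CH3)2Cl in place of isopropenyl, configured as 18 | CC(C)=CCC/C(C)=C/C[C@@]1(CC#CC(=O)OC)C(=O)[C@](CC=C(C)C)(C(C)(C)Cl)C(OC)=CC1=O
F3 | step 7 | geranyl methyl carbonate | CC(C)=CCC/C(C)=C/COC(=O)OC
F4 | step 10 | allylic alcohol, 19 with CH2OH in place of CO2Me | CC(C)=CCC/C(C)=C/C[C@]12C/C(=C/CO)C(C)(C)[C@](CC=C(C)C)(C(OC)=CC1=O)C2=O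
F5 | step 10 | enal, 19 with CHO in place of CO2Me | CC(C)=CCC/C(C)=C/C[C@]12C/C(=C/C=O)C(C)(C)[C@](CC=C(C)C)(C(OC)=CC1=O)C2=O
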